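With the labels C1 (ketone), C2=C3 (methyl on C3), cyclobutane C4–C5–C11–C10, C6 (gem-dimethyl), C7 (senecioate), C8 and C9 (angelate), cutting C5–C11 leaves the cyclohexene C1–C2–C3–C4–C10–C11 fused along C4–C10 to the seven-membered ring C4–C5–C6–C7–C8–C9–C10. With C9 as a ketone this is the retron of a type 1 intramolecular Diels–Alder reaction. That one operation forms C4–C10 and C1–C11, closes both rings and sets C4 and quaternary C10 (cis fusion). Its precursor is an acyclic bis-silyloxy trienone: E-diene C1=C2–C3=C4, isopropenyl ketone C9(=O)–C10=C11, carbinol centres C5 and C7 from two asymmetric aldol reactions. C5–C11 is closed last by enolate alkylation.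

Key step: step 9

Remark: the labels C1–C11 are used for all compounds; descriptors marked "skeleton" refer to them, all other locants belong to the systematic name.
Remark on design: O5 carries the labile triethylsilyl group and O7 the tert-butyldimethylsilyl group, so that O5 is unmasked and turned into the leaving group first; O9 stays a silyl ether through ring closure and receives the angeloyl group last.
Assumption: N-tosyl-D-valine, (−)-Ipc2BCl, 1-methoxy-2-methyl-1-(trimethylsilyloxy)prop-1-ene and angelic acid are bought.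

Step 1
Reactants: 1 (E)-3-methylpent-2-en-4-yn-1-ol
Product: 2 (E)-3-methylpenta-2,4-dien-1-ol
Conditions: H2 (1 atm), Pd/CaCO3 poisoned with Pb(OAc)2, quinoline, EtOAc, rt
Reagents that add atoms: none
Why: Lindlar semi-hydrogenation is selective for the terminal alkyne over the conjugated trisubstituted alkene, whose E geometry is kept.

Step 2
Reactants: 2 (E)-3-methylpenta-2,4-dien-1-ol
Product: 3 (E)-3-methylpenta-2,4-dienal
Conditions: MnO2, CH2Cl2, rt
Reagents that add atoms: none
Why: MnO2 oxidation of an allylic alcohol stops at the enal and leaves the diene untouched.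

Step 3
Reactants: 3 (E)-3-methylpenta-2,4-dienal; 4 1-methoxy-2-methyl-1-(trimethylsilyloxy)prop-1-ene
Product: 5 methyl (3S,4E)-3-hydroxy-2,2,5-trimethylhepta-4,6-dienoate
Conditions: N-tosyl-D-valine, BH3·THF (1 equiv each), CH2Cl2, rt; then 3 and 4, −78 °C; pH 7 buffer
Reagents that add atoms: none
Why: Asymmetric Mukaiyama aldol promoted by the valine-derived oxazaborolidinone, in which the boron-bound aldehyde is attacked 1,2 by the ketene acetal on the face left open by the D-valine-derived promoter, which should set the carbinol carbon as 3S (skeleton C5).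

Step 4
Reactants: 5 methyl (3S,4E)-3-hydroxy-2,2,5-trimethylhepta-4,6-dienoate
Product: 6 methyl (3S,4E)-2,2,5-trimethyl-3-(triethylsilyloxy)hepta-4,6-dienoate
Conditions: TESCl, imidazole, DMF, 0 °C to rt
Reagents that add atoms: chlorotriethylsilane (TESCl), CC[Si](Cl)(CC)CC
Why: Silyl ether formation on a secondary allylic alcohol, with the triethylsilyl group chosen so that O5 can later be freed in the presence of the O7 tert-butyldimethylsilyl ether.

Step 5
Reactants: 6 methyl (3S,4E)-2,2,5-trimethyl-3-(triethylsilyloxy)hepta-4,6-dienoate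
Product: 7 (3S,4E)-2,2,5-trimethyl-3-(triethylsilyloxy)hepta-4,6-dien-1-ol
Conditions: iBu2AlH, CH2Cl2, −78 to 0 °C; aq. KNaC4H4O6
Reagents that add atoms: none
Why: Hydride reduction of the neopentyl ester is taken fully to the primary alcohol, which avoids aldehyde/alcohol mixtures.

Step 6
Reactants: 7 (3S,4E)-2,2,5-trimethyl-3-(triethylsilyloxy)hepta-4,6-dien-1-ol
Product: 8 (3S,4E)-2,2,5-trimethyl-3-(triethylsilyloxy)hepta-4,6-dienal
Conditions: Dess–Martin periodinane, pyridine, CH2Cl2, 0 °C to rt
Reagents that add atoms: none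
Why: Dess–Martin oxidation gives the non-enolisable aldehyde under buffered conditions that the dienylic silyl ether tolerates.

Step 7
Reactants: 8 (3S,4E)-2,2,5-trimethyl-3-(triethylsilyloxy)hepta-4,6-dienal; 9 3-methylbut-3-en-2-one
Product: 12 (5R,7S,8E)-5-hydroxy-2,6,6,9-tetramethyl-7-(triethylsilyloxy)undeca-1,8,10-trien-3-one, via boron enolate 10 (not isolated), via boron aldolate 11 (not isolated)
Conditions: (−)-Ipc2BCl, Et3N, Et2O, −78 to 0 °C; then 8, −78 to −20 °C; H2O2, MeOH, pH 7 buffer, 0 °C
Reagents that add atoms: none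
Why: Boron-mediated aldol reaction of a methyl ketone, in which the diisopinocampheylboron dienolate adds through a cyclic transition state to the Re face of 8 under reagent control [(−)-Ipc2BCl is the antipode of the reagent that attacks the Si face], which should set 5R (skeleton C7, syn to O5), the minor epimer being removable by chromatography.

Step 8
Reactants: 12 (5R,7S,8E)-5-hydroxy-2,6,6,9-tetramethyl-7-(triethylsilyloxy)undeca-1,8,10-trien-3-one
Product: 13 (5R,7S,8E)-5-(tert-butyldimethylsilyloxy)-2,6,6,9-tetramethyl-7-(triethylsilyloxy)undeca-1,8,10-trien-3-one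
Conditions: TBSOTf, 2,6-lutidine, CH2Cl2, −78 °C
Reagents that add atoms: tert-butyldimethylsilyl triflate (TBSOTf), CC(C)(C)[Si](C)(C)OS(=O)(=O)C(F)(F)F
Why: Silylation with the silyl triflate at low temperature protects the hindered β-hydroxy ketone before retro-aldol or elimination can occur.

Step 9
Reactants: 13 (5R,7S,8E)-5-(tert-butyldimethylsilyloxy)-2,6,6,9-tetramethyl-7-(triethylsilyloxy)undeca-1,8,10-trien-3-one
Product: 14 (4aS,7R,9S,9aR)-7-(tert-butyldimethylsilyloxy)-1,4a,8,8-tetramethyl-9-(triethylsilyloxy)-3,4,4a,6,7,8,9,9a-octahydro-5H-benzo[7]annulen-5-one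
Conditions: Me2AlCl (1.5 equiv), CH2Cl2 (0.01 M), −78 to −20 °C
Reagents that add atoms: none
Why: Aluminium coordination to the C9 carbonyl lowers the LUMO of the 1,1-disubstituted dienophile C10=C11, which adds to the s-cis E-diene C1=C2–C3=C4 in a concerted, asynchronous [4+2] cycloaddition; the closest known reaction type is the Lewis-acid-promoted type 1 intramolecular Diels–Alder reaction of trienones whose carbonyl lies in the tether. The cyclohexene C1–C2–C3–C4–C10–C11 closes as the cycloaddition ring, and the seven-membered ring C4–C5–C6–C7–C8–C9–C10 closes as the tether ring, helped by the gem-dimethyl group at C6. C10 is set by the endo position of the tether carbonyl, which puts the C10 methyl cis to H4 (cis fusion, skeleton 10S). C4 is set by the C5 stereocentre: allylic strain with the C3 methyl holds H5 in the diene plane, so the tether carbon C6 and the dienophile reach one diene face while the silyloxy group covers the other (skeleton 4R). The step needs cis fusion and this one diene face; the tether enforces the regiochemistry, and the endo preference together with the allylic strain secures the stereochemistry. The cis-fused product is also the only one in which C11 can later reach C5.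

Step 10
Reactants: 14 (4aS,7R,9S,9aR)-7-(tert-butyldimethylsilyloxy)-1,4a,8,8-tetramethyl-9-(triethylsilyloxy)-3,4,4a,6,7,8,9,9a-octahydro-5H-benzo[7]annulen-5-one
Product: 15 (4aS,7R,9S,9aR)-7-(tert-butyldimethylsilyloxy)-9-hydroxy-1,4a,8,8-tetramethyl-3,4,4a,6,7,8,9,9a-octahydro-5H-benzo[7]annulen-5-one
Conditions: pyridinium p-toluenesulfonate (cat.), MeOH/CH2Cl2, 0 °C to rt
Reagents that add atoms: none
Why: Acid-catalysed methanolysis (selective silyl ether cleavage) removes the triethylsilyl ether far faster than the tert-butyldimethylsilyl ether, so only O5 is freed.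

Step 11
Reactants: 15 (4aS,7R,9S,9aR)-7-(tert-butyldimethylsilyloxy)-9-hydroxy-1,4a,8,8-tetramethyl-3,4,4a,6,7,8,9,9a-octahydro-5H-benzo[7]annulen-5-one
Product: 16 C5 methanesulfonate of 15
Conditions: MsCl, Et3N, DMAP (cat.), CH2Cl2, 0 °C
Reagents that add atoms: methanesulfonyl chloride (MsCl), CS(=O)(=O)Cl
Why: Mesylation through the sulfene pathway works on hindered secondary alcohols and retains the C5 configuration, which places the leaving group anti to C10 as the later rear-side attack by C11 requires.

Step 12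
Reactants: 16 C5 methanesulfonate of 15
Product: 17 C7 hydroxy ketone (free O7–H; C5 mesylate; C9 ketone)
Conditions: HF·pyridine, pyridine, THF, 0 °C to rt
Reagents that add atoms: none
Why: Fluoride-induced silyl ether cleavage under buffered acidic conditions frees O7 without touching the mesylate and without base that could trigger retro-aldol or β-elimination.

Step 13
Reactants: 17 C7 hydroxy ketone; 18 3-methylbut-2-enal
Product: 19 anti C9 alcohol bearing the senecioyl group on O7
Conditions: SmI2 (0.3 equiv, premixed with 18), THF, −10 °C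
Reagents that add atoms: none
Why: Evans–Tishchenko reduction, in which the samarium-bound hemiacetal of the C7 hydroxyl and 18 transfers its hydride through a six-membered chair transition state to C9, which should give the 1,3-anti alcohol (skeleton 9R) and leaves the senecioyl group on O7.

Step 14
Reactants: 19 anti C9 alcohol bearing the senecioyl group on O7
Product: 20 O9 triethylsilyl ether of 19
Conditions: TESOTf, 2,6-lutidine, CH2Cl2, −78 to −40 °C
Reagents that add atoms: triethylsilyl triflate (TESOTf), CC[Si](CC)(CC)OS(=O)(=O)C(F)(F)F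
Why: Silylation of the hindered alcohol with the silyl triflate keeps O9 as an ether through ring closure, because an acyl group there would sit 1,4 to the C11 enolate carbon and invite O-to-C acyl transfer.

Step 15
Reactants: 20 O9 triethylsilyl ether of 19
Product: 21 C1 enone of 20
Conditions: CrO3, 3,5-dimethylpyrazole, CH2Cl2, −20 °C
Reagents that add atoms: chromium trioxide, O=[Cr](=O)=O
Why: Allylic oxidation with the CrO3–3,5-dimethylpyrazole complex converts the ring methylene C1 next to the trisubstituted alkene C2=C3 into the enone carbonyl, while the electron-poor enoate, the mesylate and the silyl ether are inert to this electrophilic oxidant.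

Step 16
Reactants: 21 C1 enone of 20
Product: 23 O9-triethylsilyl cage enone, via potassium enolate 22 (not isolated)
Conditions: KN(SiMe3)2 (1.1 equiv), THF, −78 °C, then 0 °C to rt
Reagents that add atoms: none
Why: Intramolecular enolate alkylation (4-exo-tet), in which kinetic deprotonation at C11 gives the cross-conjugated enolate that displaces the C5 mesylate from the rear with inversion, so that C5 (skeleton S) and the new bridgehead C11 (skeleton R) follow from the cis fusion; O-alkylation would need a bridgehead enol ether, and the amide base is too weak to deprotonate the senecioate.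

Step 17
Reactants: 23 O9-triethylsilyl cage enone
Product: 24 cage C9 alcohol
Conditions: HF·pyridine, pyridine, THF, 0 °C to rt
Reagents that add atoms: none
Why: Fluoride-induced cleavage of the only silyl ether frees O9, and enone, ester and cyclobutane tolerate buffered HF·pyridine.

Step 18
Reactants: 24 cage C9 alcohol; 25 angelic acid
Product: 27 target CNP0277258.2, via mixed anhydride 26 (not isolated)
Conditions: 2,4,6-trichlorobenzoyl chloride, Et3N, toluene, rt; then 24, 80 °C
Reagents that add atoms: none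
Why: Yamaguchi-type esterification through the mixed anhydride acylates the hindered alcohol at oxygen, so C9 keeps its configuration, and the absence of a nucleophilic catalyst should keep the Z (angelate) geometry from isomerising to the tiglate.

Compound list
1 | (E)-3-methylpent-2-en-4-yn-1-ol | C#C/C(C)=C/CO | starting material
2 | (E)-3-methylpenta-2,4-dien-1-ol | C=C/C(C)=C/CO | intermediate
3 | (E)-3-methylpenta-2,4-dienal | C=C/C(C)=C/C=O | intermediate
4 | 1-methoxy-2-methyl-1-(trimethylsilyloxy)prop-1-ene | COC(O[Si](C)(C)C)=C(C)C | starting material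
5 | methyl (3S,4E)-3-hydroxy-2,2,5-trimethylhepta-4,6-dienoate | C=C/C(C)=C/[C@H](O)C(C)(C)C(=O)OC | intermediate
6 | methyl (3S,4E)-2,2,5-trimethyl-3-(triethylsilyloxy)hepta-4,6-dienoate | C=C/C(C)=C/[C@H](O[Si](CC)(CC)CC)C(C)(C)C(=O)OC | intermediate
7 | (3S,4E)-2,2,5-trimethyl-3-(triethylsilyloxy)hepta-4,6-dien-1-ol | C=C/C(C)=C/[C@H](O[Si](CC)(CC)CC)C(C)(C)CO | intermediate
8 | (3S,4E)-2,2,5-trimethyl-3-(triethylsilyloxy)hepta-4,6-dienal | C=C/C(C)=C/[C@H](O[Si](CC)(CC)CC)C(C)(C)C=O | intermediate
9 | 3-methylbut-3-en-2-one | CC(=O)C(C)=C | starting material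
10 | 3-methylbuta-1,3-dien-2-yl diisopinocampheylborinate (boron enolate of 9) | C=C(C)C(=C)OB([C@@H]1C[C@@H]2C[C@H]([C@H]1C)C2(C)C)[C@@H]1C[C@@H]2C[C@H]([C@H]1C)C2(C)C | intermediate (not isolated)
11 | O-diisopinocampheylboryl aldolate of 12 | C=C/C(C)=C/[C@H](O[Si](CC)(CC)CC)C(C)(C)[C@H](OB([C@@H]1C[C@@H]2C[C@H]([C@H]1C)C2(C)C)[C@@H]1C[C@@H]2C[C@H]([C@H]1C)C2(C)C)CC(=O)C(C)=C | intermediate (not isolated)
12 | (5R,7S,8E)-5-hydroxy-2,6,6,9-tetramethyl-7-(triethylsilyloxy)undeca-1,8,10-trien-3-one | C=C/C(C)=C/[C@H](O[Si](CC)(CC)CC)C(C)(C)[C@H](O)CC(=O)C(C)=C | intermediate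
13 | (5R,7S,8E)-5-(tert-butyldimethylsilyloxy)-2,6,6,9-tetramethyl-7-(triethylsilyloxy)undeca-1,8,10-trien-3-one (skeleton 5S,7R; O5 triethylsilyl, O7 tert-butyldimethylsilyl) | C=C/C(C)=C/[C@H](O[Si](CC)(CC)CC)C(C)(C)[C@H](O[Si](C)(C)C(C)(C)C)CC(=O)C(C)=C | intermediate
14 | (4aS,7R,9S,9aR)-7-(tert-butyldimethylsilyloxy)-1,4a,8,8-tetramethyl-9-(triethylsilyloxy)-3,4,4a,6,7,8,9,9a-octahydro-5H-benzo[7]annulen-5-one (cis-fused; skeleton 4R,5S,7R,10S) | O=C1C[C@@H](O[Si](C)(C)C(C)(C)C)C(C)(C)[C@@H](O[Si](CC)(CC)CC)[C@@H]2C(C)=CCC[C@]12C | intermediate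
15 | (4aS,7R,9S,9aR)-7-(tert-butyldimethylsilyloxy)-9-hydroxy-1,4a,8,8-tetramethyl-3,4,4a,6,7,8,9,9a-octahydro-5H-benzo[7]annulen-5-one | O=C1C[C@@H](O[Si](C)(C)C(C)(C)C)C(C)(C)[C@@H](O)[C@@H]2C(C)=CCC[C@]12C | intermediate
16 | C5 methanesulfonate of 15 (skeleton 4R,5S,7R,10S) | O=C1C[C@@H](O[Si](C)(C)C(C)(C)C)C(C)(C)[C@@H](OS(C)(=O)=O)[C@@H]2C(C)=CCC[C@]12C | intermediate
17 | cis-fused bicyclic C9 ketone with free C7 hydroxyl and C5 mesylate (skeleton 4R,5S,7R,10S) | O=C1C[C@@H](O)C(C)(C)[C@@H](OS(C)(=O)=O)[C@@H]2C(C)=CCC[C@]12C | intermediate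
18 | 3-methylbut-2-enal | CC(C)=CC=O | starting material
19 | cis-fused bicycle with C9 hydroxyl, C7 3-methylbut-2-enoate, C5 mesylate, C2=C3 alkene (skeleton 4R,5S,7R,9R,10S) | O[C@@H]1C[C@@H](OC(=O)C=C(C)C)C(C)(C)[C@@H](OS(C)(=O)=O)[C@@H]2C(C)=CCC[C@]12C | intermediate
20 | O9 triethylsilyl ether of 19 | CC[Si](CC)(CC)O[C@@H]1C[C@@H](OC(=O)C=C(C)C)C(C)(C)[C@@H](OS(C)(=O)=O)[C@@H]2C(C)=CCC[C@]12C | intermediate
21 | C1 enone of 20 (C1 ketone, C2=C3; skeleton 4R,5S,7R,9R,10S) | CC[Si](CC)(CC)O[C@@H]1C[C@@H](OC(=O)C=C(C)C)C(C)(C)[C@@H](OS(C)(=O)=O)[C@@H]2C(C)=CC(=O)C[C@]12C | intermediate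
22 | potassium C1–C11 enolate of 21 | CC[Si](CC)(CC)O[C@@H]1C[C@@H](OC(=O)C=C(C)C)C(C)(C)[C@@H](OS(C)(=O)=O)[C@@H]2C(C)=CC([O-])=C[C@]12C.[K+] | intermediate (not isolated)
23 | 7-(3-methylbut-2-enoyloxy)-9-(triethylsilyloxy)longipin-2-en-1-one, the tricyclic cage enone (skeleton 4R,5S,7R,9R,10R,11R) | CC[Si](CC)(CC)O[C@@H]1C[C@@H](OC(=O)C=C(C)C)C(C)(C)[C@@H]2[C@H]3C(=O)C=C(C)[C@@H]2[C@]31C | intermediate
24 | 9-hydroxy-7-(3-methylbut-2-enoyloxy)longipin-2-en-1-one (skeleton 4R,5S,7R,9R,10R,11R) | O[C@@H]1C[C@@H](OC(=O)C=C(C)C)C(C)(C)[C@@H]2[C@H]3C(=O)C=C(C)[C@@H]2[C@]31C | intermediate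
25 | angelic acid, (Z)-2-methylbut-2-enoic acid | C/C=C(/C)C(=O)O | starting material
26 | angelic 2,4,6-trichlorobenzoic anhydride | C/C=C(/C)C(=O)OC(=O)c1c(Cl)cc(Cl)cc1Cl | intermediate (not isolated)
27 | CNP0277258.2, 9-angeloyloxy-7-senecioyloxylongipin-2-en-1-one (skeleton 4R,5S,7R,9R,10R,11R) | C/C=C(/C)C(=O)O[C@@H]1C[C@@H](OC(=O)C=C(C)C)C(C)(C)[C@@H]2[C@H]3C(=O)C=C(C)[C@@H]2[C@]31C | target

Total step count: 18. Longest linear sequence: 18 steps (1 to 27); 4, 9, 18 and 25 are bought.

Steps most likely to fail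

1. Step 9. Closure through a seven-membered tether ring with formation of a quaternary centre may be slow, so that Lewis-acid ionisation of the dienylic silyl ether, polymerisation of the enone, or loss of endo and facial control takes over.

2. Step 16. Rear-side displacement at the neopentyl-type C5 may be too slow, so that E2 loss of the mesylate, equilibration to the extended dienolate with vinylogous elimination, or consumption of enolate by the senecioate competes. The fallback sets out from 16 and comes back at 27. It moves the ring closure to an ester-free substrate, where excess base and longer reaction at higher temperature are possible, and attaches both acyl groups afterwards.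
   - Ketone 16 is reduced under reagent control by CBS reduction [(S)-1-methyl-3,3-diphenyltetrahydro-1H,3H-pyrrolo[1,2-c][1,3,2]oxazaborole, catecholborane, toluene, −78 °C]; large quaternary C10 against small methylene C8 should give the 9R configuration in the C9 alcohol F1.
   - TESOTf and 2,6-lutidine give the bis-silyl ether F2.
   - CrO3 with 3,5-dimethylpyrazole gives the bis-silyl enone F3.
   - KN(SiMe3)2 or KOtBu (THF, −78 °C to rt) closes C5–C11 to the bis-silyl cage enone F4.
   - Pyridinium p-toluenesulfonate in MeOH removes only the triethylsilyl group and gives the cage C9 alcohol F5.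
   - Mixed-anhydride angeloylation as in step 18 gives the silyl angelate F6.
   - HF·pyridine frees O7 to give the hydroxy angelate F7.
   - Esterification with 3-methylbut-2-enoic acid (DCC, DMAP, CH2Cl2) gives 27.

3. Step 13. Hydride transfer from the hemiacetal of a conjugated aldehyde to the hindered ring ketone may stall, and retro-aldol cleavage or acyl scrambling of the β-hydroxy ketone may intervene. The fallback sets out from 17 and comes back at 19. It separates acylation from reduction. The C7 hydroxyl is esterified with 3-methylbut-2-enoic acid (DCC, DMAP, CH2Cl2, 0 °C) to the β-senecioyloxy ketone F8. Its C9 carbonyl is then reduced by CBS reduction with the same (S)-oxazaborolidine and catecholborane (toluene, −78 °C), which should deliver the 9R alcohol 19 under reagent control.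

Further compounds
F1 | step 16 | C9 alcohol (9R) with O7 tert-butyldimethylsilyl ether and C5 mesylate | O[C@@H]1C[C@@H](O[Si](C)(C)C(C)(C)C)C(C)(C)[C@@H](OS(C)(=O)=O)[C@@H]2C(C)=CCC[C@]12C
F2 | step 16 | bis-silyl ether (O9 triethylsilyl, O7 tert-butyldimethylsilyl, C5 mesylate) | CC[Si](CC)(CC)O[C@@H]1C[C@@H](O[Si](C)(C)C(C)(C)C)C(C)(C)[C@@H](OS(C)(=O)=O)[C@@H]2C(C)=CCC[C@]12C
F3 | step 16 | bis-silyl enone (C1 ketone of F2) | CC[Si](CC)(CC)O[C@@H]1C[C@@H](O[Si](C)(C)C(C)(C)C)C(C)(C)[C@@H](OS(C)(=O)=O)[C@@H]2C(C)=CC(=O)C[C@]12C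
F4 | step 16 | bis-silyl cage enone (O9 triethylsilyl, O7 tert-butyldimethylsilyl) | CC[Si](CC)(CC)O[C@@H]1C[C@@H](O[Si](C)(C)C(C)(C)C)C(C)(C)[C@@H]2[C@H]3C(=O)C=C(C)[C@@H]2[C@]31C
F5 | step 16 | cage C9 alcohol with O7 tert-butyldimethylsilyl ether | O[C@@H]1C[C@@H](O[Si](C)(C)C(C)(C)C)C(C)(C)[C@@H]2[C@H]3C(=O)C=C(C)[C@@H]2[C@]31C
F6 | step 16 | silyl angelate (C9 angelate, O7 tert-butyldimethylsilyl ether) | C/C=C(/C)C(=O)O[C@@H]1C[C@@H](O[Si](C)(C)C(C)(C)C)C(C)(C)[C@@H]2[C@H]3C(=O)C=C(C)[C@@H]2[C@]31C
F7 | step 16 | hydroxy angelate (C9 angelate, free C7 hydroxyl) | C/C=C(/C)C(=O)O[C@@H]1C[C@@H](O)C(C)(C)[C@@H]2[C@H]3C(=O)C=C(C)[C@@H]2[C@]31C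
F8 | step 13 | β-senecioyloxy ketone (C7 3-methylbut-2-enoate, C9 ketone, C5 mesylate) | O=C1C[C@@H](OC(=O)C=C(C)C)C(C)(C)[C@@H](OS(C)(=O)=O)[C@@H]2C(C)=CCC[C@]12C
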